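**Plan**

Numbering: the target is numbered as a hexahydro-1-benzofuran-2-one (O1, C2, C3, C3a, C4–C7, C7a; ring A = cyclohexane, ring B = lactone); acyclic compounds are numbered along their chain.
Retrosynthesis: the C4 acyl group and the allylic OH on the C7 side chain go first (esterification; SeO2 oxidation of an isopropenyl group). Then C3a–C7a and C2–C3 (with O1–C2) are cut together: ring B is O1–C7a (an aldehyde C=O) plus C3a–C3(=CH2) (the proximal C=C of a terminal allene) plus C2 (CO), and since C3a–C7a is also a bond of ring A, both rings fall back to the acyclic 6,7-dienal 15. Last, the C6–C7 bond is cut (Ireland–Claisen of allyl ester 8).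
Forward: Keck methallylation of an ynal, acrylate ring-closing metathesis (the dihydropyranone fixes the Z alkene), reduction, esterification, boron-enolate Claisen, reduction, Crabbé allene synthesis and oxidation give 15; one hetero-Pauson–Khand step then closes ring A and ring B; desilylation, acylation, allylic oxidation and desilylation finish.
Stereochemistry: C4 from the (S)-BINOL/Ti(OiPr)4 allylation; C6 and C7 together from the chair Claisen of the (Z)-alkene under a chiral boron controller; C3a and C7a from the substrate in the cyclocarbonylation; the side-chain centre from (S)-Roche ester.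

Key step: step 11

Remark: the absolute sense of the boron-controlled Claisen (step 7) and its E(O) dienolate geometry are assumed by analogy with geranyl-type 3-methylbut-3-enoates, which give the anti pair; the (S,S)-controller is equally available should the sense prove opposite.

**Route**

Step 1
Reactants: 1 3-(trimethylsilyl)prop-2-ynal
Product: 2 (3S)-5-methyl-1-(trimethylsilyl)hex-5-en-1-yn-3-ol
Conditions: tributyl(2-methylallyl)stannane, (S)-BINOL (20 mol %), Ti(OiPr)4 (10 mol %), 4 Å MS, CH2Cl2, −20 °C; aq. NaHCO3 work-up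
Reagents that add atoms: tributyl(2-methylallyl)stannane, CCCC[Sn](CCCC)(CCCC)CC(C)=C
Why: Keck asymmetric allylation; the (S)-BINOL–titanium Lewis acid is expected to direct the methallyl group to the Si face of the ynal, which gives the (S)-carbinol because the alkynyl group outranks CH2.

Step 2
Reactants: 2 (3S)-5-methyl-1-(trimethylsilyl)hex-5-en-1-yn-3-ol
Product: 3 (3S)-5-methyl-1-(trimethylsilyl)hex-5-en-1-yn-3-yl prop-2-enoate
Conditions: acryloyl chloride, Et3N, DMAP (cat.), CH2Cl2, 0 °C
Reagents that add atoms: acryloyl chloride, C=CC(=O)Cl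
Why: O-acylation of a secondary alcohol with an acid chloride under DMAP catalysis; the carbinol centre is not touched.

Step 3
Reactants: 3 (3S)-5-methyl-1-(trimethylsilyl)hex-5-en-1-yn-3-yl prop-2-enoate
Product: 4 (6S)-4-methyl-6-[(trimethylsilyl)ethynyl]-5,6-dihydro-2H-pyran-2-one
Conditions: second-generation Grubbs catalyst RuCl2(=CHPh)(PCy3)(H2IMes) (5 mol %), CH2Cl2 (0.01 M), 40 °C
Reagents that add atoms: none
Why: Ring-closing metathesis of the acrylate with the 1,1-disubstituted alkene forms the trisubstituted C3=C4 bond of the six-membered lactone, whose ring forces the cis relation of C2 and C5 needed later as the (Z)-alkene; the silyl-capped alkyne is a poor partner for ene–yne metathesis.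

Step 4
Reactants: 4 (6S)-4-methyl-6-[(trimethylsilyl)ethynyl]-5,6-dihydro-2H-pyran-2-one
Product: 5 (2Z,5S)-3-methyl-7-(trimethylsilyl)hept-2-en-6-yne-1,5-diol
Conditions: DIBAL-H (i-Bu2AlH, 3.5 equiv), CH2Cl2, −78 → 0 °C; aq. potassium sodium tartrate (KNaC4H4O6)
Reagents that add atoms: none
Why: 1,2-Reduction of the unsaturated lactone through the lactol to the ene-diol; the alkene geometry set by the ring is retained and the two hydroxyls come out differentiated (primary allylic, secondary propargylic).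

Step 5
Reactants: 5 (2Z,5S)-3-methyl-7-(trimethylsilyl)hept-2-en-6-yne-1,5-diol; 6 3-methylbut-3-enoic acid
Product: 7 (2Z,5S)-5-hydroxy-3-methyl-7-(trimethylsilyl)hept-2-en-6-yn-1-yl 3-methylbut-3-enoate
Conditions: DCC, DMAP (5 mol %), CH2Cl2, −20 °C
Reagents that add atoms: none
Why: Steglich esterification, selective for the primary allylic over the secondary propargylic hydroxyl at low temperature; little DMAP and low temperature limit migration of the β,γ-double bond into conjugation.

Step 6
Reactants: 7 (2Z,5S)-5-hydroxy-3-methyl-7-(trimethylsilyl)hept-2-en-6-yn-1-yl 3-methylbut-3-enoate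
Product: 8 (2Z,5S)-5-[(tert-butyldimethylsilyl)oxy]-3-methyl-7-(trimethylsilyl)hept-2-en-6-yn-1-yl 3-methylbut-3-enoate
Conditions: TBSCl, imidazole, DMF, 23 °C
Reagents that add atoms: tert-butyldimethylsilyl chloride, CC(C)(C)[Si](C)(C)Cl
Why: Silylation of the remaining secondary hydroxyl, which must survive enolisation, hydride reduction and the carbonylation.

Step 7
Reactants: 8 (2Z,5S)-5-[(tert-butyldimethylsilyl)oxy]-3-methyl-7-(trimethylsilyl)hept-2-en-6-yn-1-yl 3-methylbut-3-enoate
Product: 10 (2S,3R,5S)-5-[(tert-butyldimethylsilyl)oxy]-3-ethenyl-3-methyl-2-(prop-1-en-2-yl)-7-(trimethylsilyl)hept-6-ynoic acid, via boron dienolate 9 (not isolated)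
Conditions: (4R,5R)-2-bromo-1,3-bis{[3,5-bis(trifluoromethyl)phenyl]sulfonyl}-4,5-diphenyl-1,3,2-diazaborolidine (1.3 equiv), Et3N, toluene/hexane, −78 °C, then −20 → 4 °C; aqueous work-up
Reagents that add atoms: none
Why: Diastereoselective Ireland–Claisen rearrangement of a chiral boron enolate: soft enolisation at the acidic α-CH2 gives E(O) dienolate 9, which rearranges through a chair with the isopropenyl group and the (Z)-placed C4 chain axial and the methyl group equatorial, so that C2 and C3 are set together in the syn relation, while the C2-symmetric sulfonamide ligand selects the enolate face and the C5 centre is a bystander.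

Step 8
Reactants: 10 (2S,3R,5S)-5-[(tert-butyldimethylsilyl)oxy]-3-ethenyl-3-methyl-2-(prop-1-en-2-yl)-7-(trimethylsilyl)hept-6-ynoic acid
Product: 12 (2S,3R,5S)-5-[(tert-butyldimethylsilyl)oxy]-3-ethenyl-3-methyl-2-(prop-1-en-2-yl)hept-6-yn-1-ol, via silylalkynol 11 (not isolated)
Conditions: LiAlH4, THF, 0 → 23 °C; aqueous work-up; then K2CO3, MeOH, 23 °C
Reagents that add atoms: none
Why: Hydride reduction of the acid to the primary alcohol, then methanolysis of the alkynyl C–Si bond; the silyl ether and the three stereocentres are not affected.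

Step 9
Reactants: 12 (2S,3R,5S)-5-[(tert-butyldimethylsilyl)oxy]-3-ethenyl-3-methyl-2-(prop-1-en-2-yl)hept-6-yn-1-ol
Product: 14 (2S,3R,5S)-5-[(tert-butyldimethylsilyl)oxy]-3-ethenyl-3-methyl-2-(prop-1-en-2-yl)octa-6,7-dien-1-ol, via propargylic amine 13 (not isolated)
Conditions: (CH2O)n, CuI (0.5 equiv), dicyclohexylamine, 1,4-dioxane, reflux
Reagents that add atoms: paraformaldehyde (as formaldehyde), C=O
Why: Crabbé homologation: copper-mediated Mannich reaction gives amine 13, whose 1,5-hydride transfer and fragmentation turn the terminal alkyne into the terminal allene without involving the carbinol centre.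

Step 10
Reactants: 14 (2S,3R,5S)-5-[(tert-butyldimethylsilyl)oxy]-3-ethenyl-3-methyl-2-(prop-1-en-2-yl)octa-6,7-dien-1-ol
Product: 15 (2S,3R,5S)-5-[(tert-butyldimethylsilyl)oxy]-3-ethenyl-3-methyl-2-(prop-1-en-2-yl)octa-6,7-dienal
Conditions: Dess–Martin periodinane, NaHCO3, CH2Cl2, 0 °C; used at once
Reagents that add atoms: none
Why: Buffered Dess–Martin oxidation should give the α-branched, β,γ-unsaturated aldehyde without epimerisation at C2 or migration of the double bond.

Step 11
Reactants: 15 (2S,3R,5S)-5-[(tert-butyldimethylsilyl)oxy]-3-ethenyl-3-methyl-2-(prop-1-en-2-yl)octa-6,7-dienal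
Product: 17 (3aS,4S,6R,7S,7aR)-4-[(tert-butyldimethylsilyl)oxy]-6-ethenyl-6-methyl-3-methylidene-7-(prop-1-en-2-yl)hexahydro-1-benzofuran-2(3H)-one, via oxamolybdacyclopentane 16 (not isolated)
Conditions: Mo(CO)6 (1.2 equiv), DMSO (10 equiv), toluene, 100 °C
Reagents that add atoms: molybdenum hexacarbonyl Mo(CO)6 as source of one CO, [Mo].[C-]#[O+].[C-]#[O+].[C-]#[O+].[C-]#[O+].[C-]#[O+].[C-]#[O+] (CO: [C-]#[O+])
Why: Allenic hetero-Pauson–Khand reaction: zerovalent molybdenum (Mo(CO)3(DMSO)n, formed from Mo(CO)6 by CO/DMSO exchange) binds the aldehyde C=O and the proximal C6=C7 bond of the allene, oxidative cyclisation joins C1 to C6 (C7a–C3a of the product) to give divalent-molybdenum metallacycle 16 with the metal on the central allene carbon, CO insertion into that Mo–C(sp2) bond makes C2–C3, and C–O reductive elimination closes O1–C2. The closest known reaction type is the Mo(CO)6/DMSO- or Ru3(CO)12/CO-mediated cyclocarbonylation of allenyl aldehydes to fused α-methylene-γ-butyrolactones. Ring A closes in the oxidative cyclisation as a 6-exo C–C coupling onto the proximal allene carbon (the other two allene carbons stay outside the ring), and ring B closes as the [2+2+1] carbonylative annulation across that new bond. C7a and C3a are both set by the substrate: the tether should adopt the one chair in which C7-isopropenyl, C4-OTBS and C6-methyl are equatorial (the flipped chair puts OTBS and methyl 1,3-diaxial), the carbonyl oxygen then lies equatorial to avoid the axial C6 vinyl group, and the allene lies equatorial with the metal on the open periphery, which gives the trans ring fusion. The step needs proximal-bond regioselectivity (usual for molybdenum; it keeps the exocyclic methylene and excludes a seven-membered ring), chemoselectivity over the vinyl and isopropenyl groups (simple alkenes do not engage without an alkyne partner) and trans over cis fusion, which is not forced to cis here as it is when a five-membered carbocycle forms. C4 is carried as a silyl ether, not an ester, so that the α-allenyl C–O bond does not ionise on the metal.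

Step 12
Reactants: 17 (3aS,4S,6R,7S,7aR)-4-[(tert-butyldimethylsilyl)oxy]-6-ethenyl-6-methyl-3-methylidene-7-(prop-1-en-2-yl)hexahydro-1-benzofuran-2(3H)-one
Product: 18 (3aR,4S,6R,7S,7aR)-6-ethenyl-4-hydroxy-6-methyl-3-methylidene-7-(prop-1-en-2-yl)hexahydro-1-benzofuran-2(3H)-one
Conditions: HF·pyridine, pyridine/THF, 0 → 23 °C
Reagents that add atoms: none
Why: Silyl ether cleavage under non-basic conditions, chosen to avoid translactonisation to the C4 oxygen and conjugate addition to the methylene lactone.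

Step 13
Reactants: 19 methyl (2S)-3-hydroxy-2-methylpropanoate
Product: 20 methyl (2S)-3-[(tert-butyldimethylsilyl)oxy]-2-methylpropanoate
Conditions: TBSCl, imidazole, DMF, 23 °C
Reagents that add atoms: tert-butyldimethylsilyl chloride, CC(C)(C)[Si](C)(C)Cl
Why: Silylation of the primary hydroxyl of the Roche ester; the α-centre is not involved.

Step 14
Reactants: 20 methyl (2S)-3-[(tert-butyldimethylsilyl)oxy]-2-methylpropanoate
Product: 21 (2S)-3-[(tert-butyldimethylsilyl)oxy]-2-methylpropanoic acid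
Conditions: LiOH, THF/H2O, 0 °C; then 1 M HCl to pH 3
Reagents that add atoms: lithium hydroxide, [Li+].[OH-]
Why: Saponification at low temperature, under which the α-centre should not epimerise and the silyl ether survives.

Step 15
Reactants: 18 (3aR,4S,6R,7S,7aR)-6-ethenyl-4-hydroxy-6-methyl-3-methylidene-7-(prop-1-en-2-yl)hexahydro-1-benzofuran-2(3H)-one; 21 (2S)-3-[(tert-butyldimethylsilyl)oxy]-2-methylpropanoic acid
Product: 22 (3aR,4S,6R,7S,7aR)-6-ethenyl-6-methyl-3-methylidene-2-oxo-7-(prop-1-en-2-yl)octahydro-1-benzofuran-4-yl (2S)-3-[(tert-butyldimethylsilyl)oxy]-2-methylpropanoate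
Conditions: EDC·HCl, DMAP, CH2Cl2, 23 °C
Reagents that add atoms: none
Why: Steglich esterification of the equatorial secondary C4 hydroxyl; both partners keep their configuration.

Step 16
Reactants: 22 (3aR,4S,6R,7S,7aR)-6-ethenyl-6-methyl-3-methylidene-2-oxo-7-(prop-1-en-2-yl)octahydro-1-benzofuran-4-yl (2S)-3-[(tert-butyldimethylsilyl)oxy]-2-methylpropanoate
Product: 23 (3aR,4S,6R,7R,7aR)-6-ethenyl-7-(3-hydroxyprop-1-en-2-yl)-6-methyl-3-methylidene-2-oxooctahydro-1-benzofuran-4-yl (2S)-3-[(tert-butyldimethylsilyl)oxy]-2-methylpropanoate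
Conditions: SeO2 (0.3 equiv), t-BuOOH (2 equiv), CH2Cl2, 0 → 23 °C
Reagents that add atoms: selenium dioxide (oxygen transfer, catalytic), O=[Se]=O; tert-butyl hydroperoxide (terminal oxidant), CC(C)(C)OO
Why: SeO2 allylic oxidation (ene reaction, then [2,3]-sigmatropic shift): the isopropenyl group is the only alkene with reactive allylic hydrogens (the vinyl group sits on a quaternary carbon, the exocyclic methylene is electron-poor), and its CH3 is preferred over the hindered methine C7–H; the C7 descriptor changes from S to R by priority only.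

Step 17
Reactants: 23 (3aR,4S,6R,7R,7aR)-6-ethenyl-7-(3-hydroxyprop-1-en-2-yl)-6-methyl-3-methylidene-2-oxooctahydro-1-benzofuran-4-yl (2S)-3-[(tert-butyldimethylsilyl)oxy]-2-methylpropanoate
Product: 24 (3aR,4S,6R,7R,7aR)-6-ethenyl-7-(3-hydroxyprop-1-en-2-yl)-6-methyl-3-methylidene-2-oxooctahydro-1-benzofuran-4-yl (2S)-3-hydroxy-2-methylpropanoate (CNP0133858.2)
Conditions: HF·pyridine, THF, 0 °C
Reagents that add atoms: none
Why: Cleavage of the primary silyl ether under mild, non-basic conditions that should leave both esters and the methylene lactone intact.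

**Compound list**

1 | 3-(trimethylsilyl)prop-2-ynal | C[Si](C)(C)C#CC=O | starting material
2 | (3S)-5-methyl-1-(trimethylsilyl)hex-5-en-1-yn-3-ol | C[Si](C)(C)C#C[C@@H](O)CC(C)=C | intermediate
3 | (3S)-5-methyl-1-(trimethylsilyl)hex-5-en-1-yn-3-yl prop-2-enoate | C=CC(=O)O[C@@H](CC(C)=C)C#C[Si](C)(C)C | intermediate
4 | (6S)-4-methyl-6-[(trimethylsilyl)ethynyl]-5,6-dihydro-2H-pyran-2-one | CC1=CC(=O)O[C@@H](C1)C#C[Si](C)(C)C | intermediate
5 | (2Z,5S)-3-methyl-7-(trimethylsilyl)hept-2-en-6-yne-1,5-diol | OC/C=C(/C)C[C@H](O)C#C[Si](C)(C)C | intermediate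
6 | 3-methylbut-3-enoic acid | C=C(C)CC(=O)O | starting material
7 | (2Z,5S)-5-hydroxy-3-methyl-7-(trimethylsilyl)hept-2-en-6-yn-1-yl 3-methylbut-3-enoate | C=C(C)CC(=O)OC/C=C(/C)C[C@H](O)C#C[Si](C)(C)C | intermediate
8 | (2Z,5S)-5-[(tert-butyldimethylsilyl)oxy]-3-methyl-7-(trimethylsilyl)hept-2-en-6-yn-1-yl 3-methylbut-3-enoate | C=C(C)CC(=O)OC/C=C(/C)C[C@H](O[Si](C)(C)C(C)(C)C)C#C[Si](C)(C)C | intermediate
9 | E(O) boron dienolate of 8 bearing the (4R,5R)-diazaborolidine | C=C(C)/C=C(\OC/C=C(/C)C[C@H](O[Si](C)(C)C(C)(C)C)C#C[Si](C)(C)C)OB1N(S(=O)(=O)c2cc(cc(c2)C(F)(F)F)C(F)(F)F)[C@H](c2ccccc2)[C@@H](c2ccccc2)N1S(=O)(=O)c1cc(cc(c1)C(F)(F)F)C(F)(F)F | intermediate (not isolated)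
10 | (2S,3R,5S)-5-[(tert-butyldimethylsilyl)oxy]-3-ethenyl-3-methyl-2-(prop-1-en-2-yl)-7-(trimethylsilyl)hept-6-ynoic acid | C=C[C@@](C)(C[C@H](O[Si](C)(C)C(C)(C)C)C#C[Si](C)(C)C)[C@H](C(C)=C)C(O)=O | intermediate
11 | (2S,3R,5S)-5-[(tert-butyldimethylsilyl)oxy]-3-ethenyl-3-methyl-2-(prop-1-en-2-yl)-7-(trimethylsilyl)hept-6-yn-1-ol | C=C[C@@](C)(C[C@H](O[Si](C)(C)C(C)(C)C)C#C[Si](C)(C)C)[C@H](C(C)=C)CO | intermediate (not isolated)
12 | (2S,3R,5S)-5-[(tert-butyldimethylsilyl)oxy]-3-ethenyl-3-methyl-2-(prop-1-en-2-yl)hept-6-yn-1-ol | C=C[C@@](C)(C[C@H](O[Si](C)(C)C(C)(C)C)C#C)[C@H](C(C)=C)CO | intermediate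
13 | (2S,3R,5S)-5-[(tert-butyldimethylsilyl)oxy]-8-(dicyclohexylamino)-3-ethenyl-3-methyl-2-(prop-1-en-2-yl)oct-6-yn-1-ol | C=C[C@@](C)(C[C@H](O[Si](C)(C)C(C)(C)C)C#CCN(C1CCCCC1)C1CCCCC1)[C@H](C(C)=C)CO | intermediate (not isolated)
14 | (2S,3R,5S)-5-[(tert-butyldimethylsilyl)oxy]-3-ethenyl-3-methyl-2-(prop-1-en-2-yl)octa-6,7-dien-1-ol | C=C[C@@](C)(C[C@H](O[Si](C)(C)C(C)(C)C)C=C=C)[C@H](C(C)=C)CO | intermediate
15 | (2S,3R,5S)-5-[(tert-butyldimethylsilyl)oxy]-3-ethenyl-3-methyl-2-(prop-1-en-2-yl)octa-6,7-dienal | C=C[C@@](C)(C[C@H](O[Si](C)(C)C(C)(C)C)C=C=C)[C@H](C(C)=C)C=O | intermediate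
16 | oxamolybdacyclopentane fused to ring A, drawn as its Mo(CO)3 fragment (further sites DMSO) | C=C[C@@]1(C)C[C@H](O[Si](C)(C)C(C)(C)C)[C@H]2C(=C)[Mo]O[C@@H]2[C@H]1C(C)=C.[C-]#[O+].[C-]#[O+].[C-]#[O+] | intermediate (not isolated)
17 | (3aS,4S,6R,7S,7aR)-4-[(tert-butyldimethylsilyl)oxy]-6-ethenyl-6-methyl-3-methylidene-7-(prop-1-en-2-yl)hexahydro-1-benzofuran-2(3H)-one | C=C[C@@]1(C)C[C@H](O[Si](C)(C)C(C)(C)C)[C@H]2C(=C)C(=O)O[C@@H]2[C@H]1C(C)=C | intermediate
18 | (3aR,4S,6R,7S,7aR)-6-ethenyl-4-hydroxy-6-methyl-3-methylidene-7-(prop-1-en-2-yl)hexahydro-1-benzofuran-2(3H)-one | C=C[C@@]1(C)C[C@H](O)[C@H]2C(=C)C(=O)O[C@@H]2[C@H]1C(C)=C | intermediate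
19 | methyl (2S)-3-hydroxy-2-methylpropanoate | COC(=O)[C@@H](C)CO | starting material
20 | methyl (2S)-3-[(tert-butyldimethylsilyl)oxy]-2-methylpropanoate | COC(=O)[C@@H](C)CO[Si](C)(C)C(C)(C)C | intermediate
21 | (2S)-3-[(tert-butyldimethylsilyl)oxy]-2-methylpropanoic acid | OC(=O)[C@@H](C)CO[Si](C)(C)C(C)(C)C | intermediate
22 | (3aR,4S,6R,7S,7aR)-6-ethenyl-6-methyl-3-methylidene-2-oxo-7-(prop-1-en-2-yl)octahydro-1-benzofuran-4-yl (2S)-3-[(tert-butyldimethylsilyl)oxy]-2-methylpropanoate | C=C[C@@]1(C)C[C@H](OC(=O)[C@@H](C)CO[Si](C)(C)C(C)(C)C)[C@H]2C(=C)C(=O)O[C@@H]2[C@H]1C(C)=C | intermediate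
23 | (3aR,4S,6R,7R,7aR)-6-ethenyl-7-(3-hydroxyprop-1-en-2-yl)-6-methyl-3-methylidene-2-oxooctahydro-1-benzofuran-4-yl (2S)-3-[(tert-butyldimethylsilyl)oxy]-2-methylpropanoate | C=C[C@@]1(C)C[C@H](OC(=O)[C@@H](C)CO[Si](C)(C)C(C)(C)C)[C@H]2C(=C)C(=O)O[C@@H]2[C@H]1C(=C)CO | intermediate
24 | (3aR,4S,6R,7R,7aR)-6-ethenyl-7-(3-hydroxyprop-1-en-2-yl)-6-methyl-3-methylidene-2-oxooctahydro-1-benzofuran-4-yl (2S)-3-hydroxy-2-methylpropanoate | C=C[C@@]1(C)C[C@H](OC(=O)[C@@H](C)CO)[C@H]2C(=C)C(=O)O[C@@H]2[C@H]1C(=C)CO | target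

**Count and risks**

Total: 17 steps. Longest linear sequence: 15 steps (steps 1–12 and 15–17).

Most likely to fail, in this order:

1. Step 11. The metallacycle may close with a cis instead of a trans ring fusion, and the α-branched aldehyde may epimerise or decompose at 100 °C.

2. Step 7. Incomplete control of the dienolate geometry or of the enolate face would give the anti pair or material of low diastereomeric purity. The fallback sets out from 8 and comes back at 10; it replaces reagent control by separation through the fixed C5 centre. Deprotonation with LDA (LiN(i-Pr)2) in THF at −78 °C and trapping with TMSCl/Et3N gives silyl ketene acetal F1, which rearranges on warming to 23 °C to silyl ester F2 and silyl ester F3. Aqueous acid hydrolyses these to 10 and the diastereomeric acid F4, which are diastereomers because of the C5 centre and are separated by chromatography.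

3. Step 16. The allylic alcohol may be over-oxidised to the enal, conversion may stall, or the methine C7–H may be attacked. The fallback sets out from 22 and comes back at 23; it uses ene-type chlorination and solvolysis instead of direct oxygenation. NaOCl with CeCl3·7H2O in CH2Cl2/H2O at 0 °C gives allylic chloride F5 (this chlorination selects isopropenyl over vinyl groups). AgOCOCF3 (silver trifluoroacetate) in Et2O gives trifluoroacetate F6, which is hydrolysed during aqueous NaHCO3 work-up to 23.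

**Further compounds**

F1 | step 7 | trimethylsilyl ketene acetal of 8 (E(O) dienolate geometry) | C=C(C)/C=C(\OC/C=C(/C)C[C@H](O[Si](C)(C)C(C)(C)C)C#C[Si](C)(C)C)O[Si](C)(C)C
F2 | step 7 | trimethylsilyl ester of 10 | C=C[C@@](C)(C[C@H](O[Si](C)(C)C(C)(C)C)C#C[Si](C)(C)C)[C@H](C(C)=C)C(=O)O[Si](C)(C)C
F3 | step 7 | trimethylsilyl ester of F4 | C=C[C@](C)(C[C@H](O[Si](C)(C)C(C)(C)C)C#C[Si](C)(C)C)[C@@H](C(C)=C)C(=O)O[Si](C)(C)C
F4 | step 7 | (2R,3S,5S)-5-[(tert-butyldimethylsilyl)oxy]-3-ethenyl-3-methyl-2-(prop-1-en-2-yl)-7-(trimethylsilyl)hept-6-ynoic acid | C=C[C@](C)(C[C@H](O[Si](C)(C)C(C)(C)C)C#C[Si](C)(C)C)[C@@H](C(C)=C)C(O)=O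
F5 | step 16 | allylic chloride of 22 (3-chloroprop-1-en-2-yl at C7) | C=C[C@@]1(C)C[C@H](OC(=O)[C@@H](C)CO[Si](C)(C)C(C)(C)C)[C@H]2C(=C)C(=O)O[C@@H]2[C@H]1C(=C)CCl
F6 | step 16 | trifluoroacetate of 23 | C=C[C@@]1(C)C[C@H](OC(=O)[C@@H](C)CO[Si](C)(C)C(C)(C)C)[C@H]2C(=C)C(=O)O[C@@H]2[C@H]1C(=C)COC(=O)C(F)(F)F
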